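## Retrosynthetic overview

1. Key disconnection (C–O): the O1–C2 bond of upper ring C. In the forward sense chalcone 1 is closed, through catalyst-bound 2 and 3, to (2S)-flavanone 4, which fixes C2.
2. Functional-group handle: the C4 carbonyl of 4 becomes the leaving group of flavan-4-ol 5.
3. Interflavan disconnection (C4–C8): 5 plus bought (−)-epigallocatechin 6, joined through quinone methide 7 to target 8. C4 follows from C2 by substrate control.
4. Ring order: rings A and B (in 1) and the whole lower unit (rings D, E, F in 6) are bought. Ring C is the only ring made, in step 1.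

Assumption: the quinine-derived amine is taken to give the (2S)-flavanone; if screening shows the opposite sense, its quinidine-derived pseudo-enantiomer is used in its place.

## Route

Step 1
Reactants: 1 isoliquiritigenin [(E)-1-(2,4-dihydroxyphenyl)-3-(4-hydroxyphenyl)prop-2-en-1-one]
Product: 4 (2S)-liquiritigenin [(2S)-7-hydroxy-2-(4-hydroxyphenyl)chroman-4-one], via chalcone ketimine 2 (not isolated), via flavanone enamine 3 (not isolated)
Conditions: 9-amino-9-deoxy-epi-quinine [(8α,9S)-6'-methoxycinchonan-9-amine] (20 mol%), CF3CO2H (40 mol%), THF, 40 °C, 48 h; stopped near 80% conversion, 1 recovered and recycled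
Reagents that add atoms: none
Why: Proposed new method: amine–iminium catalysis of the 6-endo oxa-Michael closure of a free polyhydroxy 2'-hydroxychalcone – the primary amine condenses preferentially with the 2'-hydroxyaryl ketone (O–H···N-assisted, as in salicyl ketimines) to give 2, whose N-protonated form is electrophilic enough at C-β to offset the deactivating 4-OH while the CF3CO2H buffer keeps every phenol un-ionised; rotation of ring A brings the 2'-OH onto C-β, the quinoline wall of the catalyst blocks one face and the quinuclidinium/trifluoroacetate pair shuttles the proton, so the O1–C2 bond forms on the open face to give enamine 3 with C2 = S, and hydrolysis releases 4, which lacks the ortho-OH and is re-activated only slowly, keeping the closure under kinetic control; closest known reactions are the amine-mediated chromanone closure of the Kabbe condensation, cinchona primary-amine iminium-catalysed intramolecular oxa- and aza-Michael additions to alkyl enones, and the enzyme chalcone isomerase.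

Step 2
Reactants: 4 (2S)-liquiritigenin
Product: 5 (2S,4S)-2-(4-hydroxyphenyl)chromane-4,7-diol (2,4-cis-4',7-dihydroxyflavan-4-ol)
Conditions: NaBH4 (3 equiv), THF/EtOH, 0 °C; pH 7 phosphate buffer work-up, used crude at once
Reagents that add atoms: none
Why: Borohydride reduction of the aryl ketone, with axial hydride delivery giving mainly the 2,4-cis alcohol (4S); C2 is untouched at 0 °C, and the C4 configuration is erased in step 3.

Step 3
Reactants: 5 (2S,4S)-2-(4-hydroxyphenyl)chromane-4,7-diol, 6 (−)-epigallocatechin (4 equiv)
Product: 8 (2S)-4',7-dihydroxyflavan-(4β→8)-(−)-epigallocatechin (the target), via quinone methide 7 (not isolated)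
Conditions: 0.1 M HCl, H2O/1,4-dioxane 4:1, 20 °C, N2, 5 added over 4 h; Sephadex LH-20 (excess 6 recovered), then reversed-phase HPLC
Reagents that add atoms: none
Why: Acid ionises the p-hydroxybenzylic alcohol with loss of water to quinone methide 7 (reacting as its O-protonated flavan-4-yl cation), which is trapped by C8 of the phloroglucinol ring of excess 6 in a biomimetic proanthocyanidin-type Friedel–Crafts alkylation; axial attack on the half-chair with the 2-aryl equatorial, which also places the new 4-aryl group quasi-axial and clear of the peri C5–H, sets C4 as R (2,4-trans, 4β).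

## Compound list

1 | isoliquiritigenin, (E)-1-(2,4-dihydroxyphenyl)-3-(4-hydroxyphenyl)prop-2-en-1-one | O=C(/C=C/c1ccc(O)cc1)c1ccc(O)cc1O | starting material
2 | ketimine of 1 with the catalyst amine, 4-[(1E)-3-(2,4-dihydroxyphenyl)-3-{[(8α,9S)-6'-methoxycinchonan-9-yl]imino}prop-1-en-1-yl]phenol (reacts as its N-protonated iminium ion) | Oc1ccc(/C=C/C(=N[C@@H](c2ccnc3ccc(OC)cc23)[C@@H]2C[C@@H]3CCN2C[C@@H]3C=C)c2ccc(O)cc2O)cc1 | intermediate
3 | catalyst-bound enamine, (2S)-2-(4-hydroxyphenyl)-4-{[(8α,9S)-6'-methoxycinchonan-9-yl]amino}-2H-chromen-7-ol | Oc1ccc([C@@H]2C=C(N[C@@H](c3ccnc4ccc(OC)cc34)[C@@H]3C[C@@H]4CCN3C[C@@H]4C=C)c3ccc(O)cc3O2)cc1 | intermediate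
4 | (2S)-liquiritigenin, (2S)-7-hydroxy-2-(4-hydroxyphenyl)chroman-4-one | O=C1C[C@@H](c2ccc(O)cc2)Oc2cc(O)ccc12 | intermediate
5 | (2S,4S)-2-(4-hydroxyphenyl)chromane-4,7-diol (2,4-cis; minor C4 epimer carried along) | O[C@H]1C[C@@H](c2ccc(O)cc2)Oc2cc(O)ccc12 | intermediate
6 | (−)-epigallocatechin, (2R,3R)-2-(3,4,5-trihydroxyphenyl)chromane-3,5,7-triol | O[C@@H]1Cc2c(O)cc(O)cc2O[C@@H]1c1cc(O)c(O)c(O)c1 | starting material
7 | p-quinone methide, (2S)-2-(4-hydroxyphenyl)-2,3-dihydro-7H-chromen-7-one | O=C1C=CC2=CC[C@@H](c3ccc(O)cc3)OC2=C1 | intermediate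
8 | (2R,3R)-8-[(2S,4R)-7-hydroxy-2-(4-hydroxyphenyl)chroman-4-yl]-2-(3,4,5-trihydroxyphenyl)chromane-3,5,7-triol | Oc1ccc([C@@H]2C[C@@H](c3c(O)cc(O)c4c3O[C@H](c3cc(O)c(O)c(O)c3)[C@H](O)C4)c3ccc(O)cc3O2)cc1 | target

## Step count and risks

Total step count: 3. Longest linear sequence: 3 (1 → 4 → 5 → 8; 6 enters at step 3).

Step 1 (the new C–O closure) is the most likely to fail. The iminium may form slowly on this aryl ketone, face selection is untested, and the chalcone/flavanone equilibrium caps conversion and erodes ee if the reaction is left too long. The fallback sets out from 1. Thermal closure (NaOAc, EtOH, reflux) gives racemic liquiritigenin F1. Asymmetric transfer hydrogenation under kinetic resolution then follows, with RuCl[(S,S)-TsDPEN](p-cymene) (a divalent ruthenium complex, 1 mol%), HCO2H/Et3N 1:1 (kept near neutral so that acid-labile 5 survives), EtOAc, 25 °C, stopped near 50% conversion. The catalyst delivers hydride to the face that gives the (4S)-benzylic alcohol, which is the unhindered face only in the (2S)-ketone, so the cis-alcohol 5 is formed directly. The unreacted (2R)-liquiritigenin F2 is separated and returned to F1 by the same NaOAc treatment. The fallback comes back to the route at 5 and replaces steps 1 and 2; here C2 is selected in the hydride transfer rather than in the ring closure.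

Step 3 (the coupling) is the second. Expected by-products are the C6-linked regioisomer, the 4α (2,4-cis) epimer, self-condensation of 5 and double alkylation of 6; an isolated yield of roughly one third is realistic. The fallback sets out from 5. Treatment with BnSH in AcOH at 20 °C gives the benzyl thioether F3 [(2S,4R)-4-(benzylsulfanyl)-2-(4-hydroxyphenyl)chroman-7-ol, with its C4 epimer], which can be stored and chromatographed. Thiophilic activation with AgBF4 (2.5 equiv) in THF at 0 °C in the presence of 6 (4 equiv) then releases the same electrophile slowly in an aprotic medium without added acid, which suppresses self-condensation. The fallback comes back at 8.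

Step 2 (the reduction) is the third. The 7-phenoxide formed under borohydride deactivates the carbonyl and could allow base-induced ring opening, which would erode the C2 configuration; 5 is also labile on work-up. The fallback sets out from 4. Silylation (triisopropylsilyl chloride, imidazole, DMF, 0 °C) gives the bis(triisopropylsilyl) ether F4. NaBH4 in THF/EtOH at 0 °C then reduces the now non-ionisable ketone cleanly to the stable silylated flavan-4-ol F5. Buffered desilylation (Bu4NF/AcOH 1:1, THF, 0 °C) liberates 5 immediately before the coupling. The fallback comes back at 5.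

## Further compounds

F1 | step 1 | racemic liquiritigenin, 7-hydroxy-2-(4-hydroxyphenyl)chroman-4-one | O=C1CC(c2ccc(O)cc2)Oc2cc(O)ccc12
F2 | step 1 | (2R)-liquiritigenin | O=C1C[C@H](c2ccc(O)cc2)Oc2cc(O)ccc12
F3 | step 3 | (2S,4R)-4-(benzylsulfanyl)-2-(4-hydroxyphenyl)chroman-7-ol | Oc1ccc([C@@H]2C[C@@H](SCc3ccccc3)c3ccc(O)cc3O2)cc1
F4 | step 2 | (2S)-7-(triisopropylsilyloxy)-2-[4-(triisopropylsilyloxy)phenyl]chroman-4-one | O=C1C[C@@H](c2ccc(O[Si](C(C)C)(C(C)C)C(C)C)cc2)Oc2cc(O[Si](C(C)C)(C(C)C)C(C)C)ccc12
F5 | step 2 | (2S,4S)-7-(triisopropylsilyloxy)-2-[4-(triisopropylsilyloxy)phenyl]chroman-4-ol | O[C@H]1C[C@@H](c2ccc(O[Si](C(C)C)(C(C)C)C(C)C)cc2)Oc2cc(O[Si](C(C)C)(C(C)C)C(C)C)ccc12
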